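The 1,2-dioxan-3-ol ring is cut at C4–C5, C6–O and O–C3. Carbons C1–C4 (ester C1, methylene C2, hemiketal C3, methyl-bearing C4) are a masked γ-branched acetoacetate. Folding C1 and C3 into the two carbonyls of a four-membered 1,3-dione places C4 between them, where an enol radical can form. One Mn(OAc)3-catalysed aerobic operation joins this carbon to the CH2 terminus of the C5=C6 alkene, attaches dioxygen at tertiary C6 and closes the peroxy hemiketal. The precursors are (R)-2,4-dimethyl-12-phenyldodec-1-ene, 2-methylcyclobutane-1,3-dione and O2. Opening of the strained ring in methanol later releases C1 as the methyl ester.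

Key step: step 7

Remark on numbering: C1–C6 are the carbons of the target chain (C1 ester carbon, C2 CH2, C3 hemiketal carbon, C4 methyl-bearing CH, C5 ring CH2, C6 peroxide-bearing quaternary carbon).

Assumption: C3 of the target equilibrates through the open hydroperoxy keto ester and C4 is set by uncontrolled protonation, so both are fixed by reclosure and separation; C6 is formed without control and its epimer is removed at the end.

Step 1
Reactants: 1 (R)-4-benzyl-3-propanoyl-1,3-oxazolidin-2-one; 2 3-bromo-2-methylprop-1-ene
Product: 4 (R)-4-benzyl-3-[(2S)-2,4-dimethylpent-4-enoyl]-1,3-oxazolidin-2-one, via sodium enolate 3 (not isolated)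
Conditions: NaN(SiMe3)2, THF, −78 °C; then 2, −78 → −40 °C
Reagents that add atoms: none
Why: Evans auxiliary alkylation, in which the chelated Z-enolate 3 is attacked by the allylic bromide on the face opposite the benzyl group of the auxiliary, which sets the (S) methyl centre; the minor diastereomer is removed by chromatography.

Step 2
Reactants: 4 (R)-4-benzyl-3-[(2S)-2,4-dimethylpent-4-enoyl]-1,3-oxazolidin-2-one
Product: 5 (S)-2,4-dimethylpent-4-en-1-ol
Conditions: LiBH4, H2O (1 equiv), Et2O, 0 °C
Reagents that add atoms: none
Why: Reductive removal of the auxiliary by hydride attack at the exocyclic imide carbonyl, which leaves the α-stereocentre and the 1,1-disubstituted alkene untouched.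

Step 3
Reactants: 5 (S)-2,4-dimethylpent-4-en-1-ol
Product: 6 (S)-2,4-dimethylpent-4-en-1-yl 4-methylbenzenesulfonate
Conditions: TsCl, Et3N, DMAP (cat.), CH2Cl2, 0 → 23 °C
Reagents that add atoms: 4-toluenesulfonyl chloride (TsCl), Cc1ccc(cc1)S(=O)(=O)Cl
Why: Routine sulfonylation of a primary alcohol that touches no stereocentre.

Step 4
Reactants: 6 (S)-2,4-dimethylpent-4-en-1-yl 4-methylbenzenesulfonate; 7 (7-bromoheptyl)benzene
Product: 9 (R)-2,4-dimethyl-12-phenyldodec-1-ene, via 7-phenylheptylmagnesium bromide 8 (not isolated)
Conditions: 7, Mg, THF, 40 °C; then 6, Li2CuCl4 (5 mol%), THF, −20 → 23 °C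
Reagents that add atoms: none
Why: Copper-catalysed alkyl–alkyl cross-coupling of a primary tosylate and a primary Grignard reagent, which leaves the adjacent stereocentre and the alkene alone (the descriptor changes from S to R only through the CIP priorities).

Step 5
Reactants: 10 propanoyl chloride; 11 ethoxyethyne
Product: 13 3-ethoxy-4-methylcyclobut-2-en-1-one (racemic), via methylketene 12 (not isolated)
Conditions: Et3N, Et2O, 0 → 23 °C, 10 added slowly to 11
Reagents that add atoms: none
Why: Dehydrochlorination gives methylketene, which undergoes a regioselective [2+2] cycloaddition with the ynol ether (alkyne CH to the ketene carbonyl carbon) to the 3-ethoxycyclobutenone.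

Step 6
Reactants: 13 3-ethoxy-4-methylcyclobut-2-en-1-one
Product: 14 2-methylcyclobutane-1,3-dione (handled as its enol, 3-hydroxy-2-methylcyclobut-2-en-1-one)
Conditions: 1 M HCl, THF/H2O, 0 → 23 °C
Reagents that add atoms: water, O
Why: Acid hydrolysis of the vinylogous ester by addition–elimination at C3 frees the vinylogous acid, and the racemic centre of 13 disappears on tautomerisation.

Step 7
Reactants: 9 (R)-2,4-dimethyl-12-phenyldodec-1-ene; 14 2-methylcyclobutane-1,3-dione; 15 dioxygen
Product: 17 (1S,4S,6R)-1-hydroxy-4,6-dimethyl-4-[(2R)-2-methyl-10-phenyldecyl]-2,3-dioxabicyclo[4.2.0]octan-7-one, via hydroperoxy dione 16 (not isolated)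
Conditions: 14 (3 equiv), Mn(OAc)3·2H2O (20 mol%), O2 (1 atm), AcOH, 23 °C
Reagents that add atoms: none
Why: Proposed new method: Mn(OAc)3 (trivalent manganese) converts the enol of 14 into an electrophilic radical at the methyl-bearing carbon, which adds to the CH2 terminus of 9; the tertiary radical captures O2, the peroxyl radical is reduced by divalent manganese (which returns the trivalent salt) to hydroperoxy dione 16, and 16 closes to 17. The closest known reaction type is the Mn(OAc)3/O2 three-component synthesis of 1,2-dioxan-3-ols from 1,3-diketones or cyclohexane-1,3-diones and 1,1-disubstituted alkenes; a cyclobutane-1,3-dione has not been used as the dicarbonyl partner. The 1,2-dioxane ring closes by 6-exo-trig addition of the hydroperoxide oxygen to a ring carbonyl (hemiketalisation). The peroxide-bearing carbon C4 of 17 is formed without facial control, since O2 meets a planar radical remote from the existing centre, so its epimer is expected in a similar amount and is carried on unseparated; C1 and C6 are tied to each other by the obligatory cis fusion of the four-membered ring and relate to C4 only through reversible hemiketal closure on either carbonyl, which does not matter because both carbonyls lead to the same keto ester in step 8. The step needs radical formation at the methyl-bearing carbon and not at the ring CH2 of 14 (the methyl-substituted enol is the dominant and more electron-rich tautomer), addition at the alkene CH2 (it gives the tertiary radical), and O2 capture faster than oxidation of that radical (O2 atmosphere); excess 14 suppresses a second oxidation at the ring CH2 of the product.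

Step 8
Reactants: 17 (1S,4S,6R)-1-hydroxy-4,6-dimethyl-4-[(2R)-2-methyl-10-phenyldecyl]-2,3-dioxabicyclo[4.2.0]octan-7-one
Product: 21 methyl 2-[(3S,4R,6S)-3-hydroxy-4,6-dimethyl-6-[(2R)-2-methyl-10-phenyldecyl]-1,2-dioxan-3-yl]acetate, via hydroxycyclobutenone 18 (not isolated), via hydroxyvinylketene 19 (not isolated), via hydroperoxy keto ester 20 (not isolated)
Conditions: MeOH/PhMe (1:1), 80 °C, sealed tube, dark; then preparative HPLC
Reagents that add atoms: methanol, CO
Why: Reopening of the peroxy hemiketal of 17 and enolisation toward the ring CH2 give 3-hydroxycyclobutenone 18, whose thermal 4π-electrocyclic ring opening (cyclobutenone to vinylketene) can break only the bond between the quaternary carbon and the carbonyl, so capture of ketene 19 by the large excess of methanol and ketonisation should give keto ester 20, which closes on the C3 ketone with the hydroxyl axial (anomeric effect) and cis to an equatorial C4 methyl; C4 is protonated without control and only a weak bias is expected, because its epimers differ in whether the methyl group or the side chain is axial at C6, so HPLC removes the C4 epimer (which can be re-equilibrated through the enol of its open form and separated again) and the two isomers of the C6-epimeric series.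

Compound list
1 | (R)-4-benzyl-3-propanoyl-1,3-oxazolidin-2-one | CCC(=O)N1[C@H](Cc2ccccc2)COC1=O | starting material
2 | 3-bromo-2-methylprop-1-ene | C=C(C)CBr | starting material
3 | sodium (Z)-enolate of 1 | C/C=C(\[O-])N1[C@H](Cc2ccccc2)COC1=O.[Na+] | intermediate (not isolated)
4 | (R)-4-benzyl-3-[(2S)-2,4-dimethylpent-4-enoyl]-1,3-oxazolidin-2-one | C=C(C)C[C@H](C)C(=O)N1[C@H](Cc2ccccc2)COC1=O | intermediate
5 | (S)-2,4-dimethylpent-4-en-1-ol | C=C(C)C[C@H](C)CO | intermediate
6 | (S)-2,4-dimethylpent-4-en-1-yl 4-methylbenzenesulfonate | C=C(C)C[C@H](C)COS(=O)(=O)c1ccc(C)cc1 | intermediate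
7 | (7-bromoheptyl)benzene | BrCCCCCCCc1ccccc1 | starting material
8 | 7-phenylheptylmagnesium bromide | Br[Mg]CCCCCCCc1ccccc1 | intermediate (not isolated)
9 | (R)-2,4-dimethyl-12-phenyldodec-1-ene | C=C(C)C[C@H](C)CCCCCCCCc1ccccc1 | intermediate
10 | propanoyl chloride | CCC(=O)Cl | starting material
11 | ethoxyethyne | CCOC#C | starting material
12 | methylketene (prop-1-en-1-one) | CC=C=O | intermediate (not isolated)
13 | 3-ethoxy-4-methylcyclobut-2-en-1-one (racemic) | CCOC1=CC(=O)C1C | intermediate
14 | 2-methylcyclobutane-1,3-dione | CC1C(=O)CC1=O | intermediate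
15 | dioxygen | O=O | starting material
16 | 2-[(2S,4R)-2-hydroperoxy-2,4-dimethyl-12-phenyldodecyl]-2-methylcyclobutane-1,3-dione | OO[C@@](C)(C[C@H](C)CCCCCCCCc1ccccc1)CC1(C)C(=O)CC1=O | intermediate (not isolated)
17 | (1S,4S,6R)-1-hydroxy-4,6-dimethyl-4-[(2R)-2-methyl-10-phenyldecyl]-2,3-dioxabicyclo[4.2.0]octan-7-one | O=C1C[C@]2(O)OO[C@@](C)(C[C@H](C)CCCCCCCCc3ccccc3)C[C@]12C | intermediate
18 | 4-[(2S,4R)-2-hydroperoxy-2,4-dimethyl-12-phenyldodecyl]-3-hydroxy-4-methylcyclobut-2-en-1-one (enol of the open form, both epimers at the ring carbon) | OO[C@@](C)(C[C@H](C)CCCCCCCCc1ccccc1)CC1(C)C(O)=CC1=O | intermediate (not isolated)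
19 | (6S,8R)-6-hydroperoxy-3-hydroxy-4,6,8-trimethyl-16-phenylhexadeca-1,3-dien-1-one | O=C=CC(O)=C(C)C[C@@](C)(OO)C[C@H](C)CCCCCCCCc1ccccc1 | intermediate (not isolated)
20 | methyl (6S,8R)-6-hydroperoxy-4,6,8-trimethyl-3-oxo-16-phenylhexadecanoate (C4 epimers) | COC(=O)CC(=O)C(C)C[C@@](C)(OO)C[C@H](C)CCCCCCCCc1ccccc1 | intermediate (not isolated)
21 | methyl 2-[(3S,4R,6S)-3-hydroxy-4,6-dimethyl-6-[(2R)-2-methyl-10-phenyldecyl]-1,2-dioxan-3-yl]acetate | COC(=O)C[C@]1(O)OO[C@@](C)(C[C@H](C)CCCCCCCCc2ccccc2)C[C@H]1C | target

Total step count: 8. Longest linear sequence: 6 (steps 1, 2, 3, 4, 7, 8).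

Steps most likely to fail

1. Step 7. The strongly acidic dione may be oxidised to its radical too slowly or unselectively, the product may be oxidised again at its ring CH2, or the cyclobutanone peroxy hemiketal may rearrange with loss of the O–O bond. The fallback uses known chemistry, sets out from 9 and returns at 20, which closes to 21. Ozonolysis of 9 (O3, CH2Cl2, −78 °C; then PPh3) gives (R)-4-methyl-12-phenyldodecan-2-one F1. Kinetic enolisation at the methyl group (LiN(iPr)2, THF, −78 °C) and trapping with PhNTf2 gives (R)-4-methyl-12-phenyldodec-1-en-2-yl trifluoromethanesulfonate F2. Negishi coupling (Pd(PPh3)4, THF/DMA, 23 °C) with (3-methoxy-2-methyl-3-oxopropyl)zinc iodide F3, made from methyl 3-iodo-2-methylpropanoate and zinc dust, gives methyl (6R)-2,6-dimethyl-4-methylidene-14-phenyltetradecanoate F4. Crossed Claisen condensation with the lithium enolate of methyl acetate gives methyl (8R)-4,8-dimethyl-6-methylidene-3-oxo-16-phenylhexadecanoate F5. Mukaiyama–Isayama hydroperoxysilylation (Co(acac)2, O2, Et3SiH, 23 °C) places the peroxide at the tertiary carbon and gives methyl (8R)-4,6,8-trimethyl-3-oxo-16-phenyl-6-[(triethylsilyl)peroxy]hexadecanoate F6. Desilylation (HF·pyridine, THF, 0 °C) frees 20 together with its C6 epimer; 20 closes to 21, which is separated from its stereoisomers as in step 8.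

2. Step 8. The O–O bond may be lost by homolysis or by acid-induced rearrangement of the peroxy hemiketal before the four-membered ring opens, or the hydroperoxide may add to the ketene within the molecule. The fallback protects the peroxide before the ring is opened, sets out from 17 and returns at 20. Silylation of 17 through its open form (TBSCl, imidazole, CH2Cl2, 0 °C) caps the enol and the hydroperoxide and gives 3-[(tert-butyldimethylsilyl)oxy]-4-{(2S,4R)-2-[(tert-butyldimethylsilyl)peroxy]-2,4-dimethyl-12-phenyldodecyl}-4-methylcyclobut-2-en-1-one F7. In this compound no hemiketal can form; heating in MeOH/PhMe (80 °C) opens the ring, removes the enol silyl group and gives methyl (6S,8R)-6-[(tert-butyldimethylsilyl)peroxy]-4,6,8-trimethyl-3-oxo-16-phenylhexadecanoate F8. HF·pyridine (THF, 0 °C) then frees 20, which closes to 21.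

3. Step 5. Self-dimerisation of methylketene may outrun the cycloaddition. The fallback uses a ketene that does not dimerise under these conditions, sets out from 11 and returns at 14. Deprotonation and methylation of 11 (n-BuLi, THF, −78 °C; MeI) gives 1-ethoxyprop-1-yne F9. Cycloaddition with dichloroketene F10, generated from trichloroacetyl chloride and Zn/Cu couple in Et2O, gives 4,4-dichloro-3-ethoxy-2-methylcyclobut-2-en-1-one F11. Reductive dechlorination (Zn, AcOH, TMEDA, EtOH, 0 °C) gives 3-ethoxy-2-methylcyclobut-2-en-1-one F12, and hydrolysis as in step 6 gives 14.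

Further compounds
F1 | step 7 | (R)-4-methyl-12-phenyldodecan-2-one | CC(=O)C[C@H](C)CCCCCCCCc1ccccc1
F2 | step 7 | (R)-4-methyl-12-phenyldodec-1-en-2-yl trifluoromethanesulfonate | C=C(OS(=O)(=O)C(F)(F)F)C[C@H](C)CCCCCCCCc1ccccc1
F3 | step 7 | (3-methoxy-2-methyl-3-oxopropyl)zinc iodide | COC(=O)C(C)C[Zn]I
F4 | step 7 | methyl (6R)-2,6-dimethyl-4-methylidene-14-phenyltetradecanoate | COC(=O)C(C)CC(=C)C[C@H](C)CCCCCCCCc1ccccc1
F5 | step 7 | methyl (8R)-4,8-dimethyl-6-methylidene-3-oxo-16-phenylhexadecanoate | COC(=O)CC(=O)C(C)CC(=C)C[C@H](C)CCCCCCCCc1ccccc1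
F6 | step 7 | methyl (8R)-4,6,8-trimethyl-3-oxo-16-phenyl-6-[(triethylsilyl)peroxy]hexadecanoate | COC(=O)CC(=O)C(C)CC(C)(OO[Si](CC)(CC)CC)C[C@H](C)CCCCCCCCc1ccccc1
F7 | step 8 | 3-[(tert-butyldimethylsilyl)oxy]-4-{(2S,4R)-2-[(tert-butyldimethylsilyl)peroxy]-2,4-dimethyl-12-phenyldodecyl}-4-methylcyclobut-2-en-1-one | CC(C)(C)[Si](C)(C)OO[C@@](C)(C[C@H](C)CCCCCCCCc1ccccc1)CC1(C)C(O[Si](C)(C)C(C)(C)C)=CC1=O
F8 | step 8 | methyl (6S,8R)-6-[(tert-butyldimethylsilyl)peroxy]-4,6,8-trimethyl-3-oxo-16-phenylhexadecanoate | COC(=O)CC(=O)C(C)C[C@@](C)(OO[Si](C)(C)C(C)(C)C)C[C@H](C)CCCCCCCCc1ccccc1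
F9 | step 5 | 1-ethoxyprop-1-yne | CCOC#CC
F10 | step 5 | dichloroketene | ClC(Cl)=C=O
F11 | step 5 | 4,4-dichloro-3-ethoxy-2-methylcyclobut-2-en-1-one | CCOC1=C(C)C(=O)C1(Cl)Cl
F12 | step 5 | 3-ethoxy-2-methylcyclobut-2-en-1-one | CCOC1=C(C)C(=O)C1
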